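**Retrosynthetic overview**

1. The last bond made is the C4 carboxamide, by acyl transfer from the N-acyl oxazolidinone of the finished core 15 to the side-chain amine 22 (built from glycolaldehyde, a stabilised ylide and mono-Boc-putrescine).
2. The oxepinone ring (O1–C2–C3–C4–C5–C5a–C9a) is the only ring the route builds. It is closed in one operation as a formal [4+3] annulation that makes C2–C3 (Michael addition) and C5–C5a (Houben–Hoesch acylation) from aryloxy ester 6 and cyanoacrylimide 10.
3. Enabling feature: the ketone carbon C5 sits on C5a of ring A, ortho to the ether oxygen O1 and ortho/para to the two methoxy groups (a phloroglucinol-type nucleophilic carbon); C2 is the α-carbon of a carboxylic acid that also bears O1 and an aryl group (a stabilised carbanion); C3–C4–C5 is a benzylidene-malonyl unit (C3 a Michael terminus, C5 masked as a nitrile, the C4 carboxyl as a chiral imide).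
4. Fragment 1 (6): (4-hydroxyphenyl)acetic acid → double trichloroethyl protection → benzylic bromide → ether with 3,5-dimethoxyphenol. Fragment 2 (10): α-cyanocinnamic acid + (S)-4-benzyl-1,3-oxazolidin-2-one.
5. Ring order: ring A, the C2 aryl ring and the C3 phenyl ring are bought; the oxepinone ring forms in step 6; the two trichloroethyl groups leave in step 7 and the temporary oxazolidinone ring in step 12.

Key step: step 6

Remark: C4, the CH between the C5 ketone and the C4 acyl group, is taken to be configurationally labile (β-dicarbonyl α-carbon) and to rest trans to the C3 phenyl group, which is the relation in the target.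

**Route**

Step 1
Reactants: 1 (4-hydroxyphenyl)acetic acid
Product: 2 (4-hydroxyphenyl)acetic acid 2,2,2-trichloroethyl ester
Conditions: Cl3CCH2OH (1.5 equiv), TsOH·H2O (cat.), toluene, reflux, Dean–Stark trap
Reagents that add atoms: 2,2,2-trichloroethanol, OCC(Cl)(Cl)Cl
Why: Fischer esterification driven by azeotropic removal of water acylates only the alcohol, since the phenol does not esterify under acid catalysis.

Step 2
Reactants: 2 (4-hydroxyphenyl)acetic acid 2,2,2-trichloroethyl ester
Product: 3 [4-(2,2,2-trichloroethoxycarbonyloxy)phenyl]acetic acid 2,2,2-trichloroethyl ester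
Conditions: Cl3CCH2OCOCl, pyridine, CH2Cl2, 0 °C
Reagents that add atoms: 2,2,2-trichloroethyl chloroformate, ClC(=O)OCC(Cl)(Cl)Cl
Why: Pyridine-mediated O-acylation of the phenol by the chloroformate gives an aryl carbonate that should survive radical bromination, amide base at low temperature and strong acid, and that falls to zinc together with the ester.

Step 3
Reactants: 3 [4-(2,2,2-trichloroethoxycarbonyloxy)phenyl]acetic acid 2,2,2-trichloroethyl ester
Product: 4 bromo[4-(2,2,2-trichloroethoxycarbonyloxy)phenyl]acetic acid 2,2,2-trichloroethyl ester (racemic)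
Conditions: NBS (1.05 equiv), AIBN (cat.), PhCF3, 85 °C
Reagents that add atoms: N-bromosuccinimide, BrN1C(=O)CCC1=O
Why: Wohl–Ziegler bromination at the only benzylic position, which is also α to the ester; the stereocentre formed is racemic and is erased in step 6.

Step 4
Reactants: 4 bromo[4-(2,2,2-trichloroethoxycarbonyloxy)phenyl]acetic acid 2,2,2-trichloroethyl ester; 5 phloroglucinol dimethyl ether (3,5-dimethoxyphenol)
Product: 6 (3,5-dimethoxyphenoxy)[4-(2,2,2-trichloroethoxycarbonyloxy)phenyl]acetic acid 2,2,2-trichloroethyl ester (racemic)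
Conditions: K2CO3, acetone, 20 °C
Reagents that add atoms: none
Why: Williamson-type SN2 displacement of the activated secondary benzylic α-bromo ester by the phenoxide, with O-alkylation expected under K2CO3/acetone; the product is racemic, which does not matter because C2 is planarised in step 6.

Step 5
Reactants: 7 (E)-2-cyano-3-phenylprop-2-enoic acid (α-cyanocinnamic acid); 8 (S)-4-benzyl-1,3-oxazolidin-2-one
Product: 10 (S)-4-benzyl-3-[(E)-2-cyano-3-phenylprop-2-enoyl]-1,3-oxazolidin-2-one, via acid chloride 9 (not isolated)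
Conditions: (COCl)2, DMF (cat.), CH2Cl2, 0 → 20 °C, evaporate; then 8, Et3N, DMAP (cat.), CH2Cl2, 0 → 20 °C
Reagents that add atoms: none
Why: Acid chloride formation followed by DMAP-catalysed N-acylation of the oxazolidinone keeps the (E)-alkene (phenyl cis to cyano) and installs an auxiliary that is both the chirality source for step 6 and the acyl activation for step 12.

Step 6
Reactants: 6 (3,5-dimethoxyphenoxy)[4-(2,2,2-trichloroethoxycarbonyloxy)phenyl]acetic acid 2,2,2-trichloroethyl ester; 10 (S)-4-benzyl-3-[(E)-2-cyano-3-phenylprop-2-enoyl]-1,3-oxazolidin-2-one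
Product: 14 (2S,3S,4R)-4-[(S)-4-benzyl-2-oxo-1,3-oxazolidine-3-carbonyl]-6,8-dimethoxy-5-oxo-3-phenyl-2-[4-(2,2,2-trichloroethoxycarbonyloxy)phenyl]-2,3,4,5-tetrahydro-1-benzoxepine-2-carboxylic acid 2,2,2-trichloroethyl ester, via lithium enolate 11 (not isolated), via Michael adduct 12 (not isolated), via ketiminium triflate 13 (not isolated)
Conditions: LiN(SiMe3)2 (1.05 equiv), toluene, −78 °C; 10 in CH2Cl2, −78 °C; then CF3SO3H (10 equiv), −78 → 0 °C; then H2O/MeCN, 40 °C
Reagents that add atoms: water, O
Why: Proposed new method: the chelated lithium enolate 11 adds 1,4 to the cyano- and imide-activated alkene of 10 (C2–C3 bond), the resulting anion is protonated to 12, and in CF3SO3H the N-protonated nitrile is attacked by the ring A carbon ortho to O1 in an intramolecular Houben–Hoesch reaction (C5–C5a bond), the ketiminium salt 13 being hydrolysed to the ketone on work-up. Each half is known chemistry (ester enolate Michael additions to arylidene cyanoacetyl acceptors; acid-mediated Hoesch cyclisation of aryloxy nitriles of phloroglucinol ethers to chromanones) and the closest one-pot analogy is the domino conjugate addition/Friedel–Crafts acylation of alkylidene Meldrum's acids, but the union of the two as a formal [4+3] annulation to a benzoxepinone is new. The oxepinone ring closes in the 7-exo-dig mode by electrophilic aromatic substitution at the nitrilium carbon. C3 is set by the auxiliary, since Li+ held between the two imide carbonyls (syn, s-cis acryloyl) lets the benzyl group cover the Si face of the β-carbon so that the enolate enters on the Re face; C2 is set by a closed, lithium-bridged synclinal transition state of the chelated enolate (aryloxy oxygen cis to O–Li) in which the acyl group of 10 lies over the O–Li side and the β-hydrogen, not the phenyl group, over the crowded sector between the C2 aryl and the ester alkoxy group, which gives the cis relation of the C2 aryl and C3 phenyl groups; C4 is an acidic β-keto imide centre that settles trans to the C3 phenyl group. The step needs 1,4- over 1,2-addition (soft, hindered tertiary enolate against a doubly activated alkene), ring closure on ring A and not on the C3 phenyl or the C2 aryl ring (phloroglucinol-type activation of C5a against an unactivated phenyl and a carbonate-deactivated aryl ring, the para carbon of ring A being out of reach), and acylation by the nitrile and not by the imide or the hindered C2 ester carbonyl (the linear nitrilium ion is the strongest and least hindered electrophile present).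

Step 7
Reactants: 14 (2S,3S,4R)-4-[(S)-4-benzyl-2-oxo-1,3-oxazolidine-3-carbonyl]-6,8-dimethoxy-5-oxo-3-phenyl-2-[4-(2,2,2-trichloroethoxycarbonyloxy)phenyl]-2,3,4,5-tetrahydro-1-benzoxepine-2-carboxylic acid 2,2,2-trichloroethyl ester
Product: 15 (2S,3S,4R)-4-[(S)-4-benzyl-2-oxo-1,3-oxazolidine-3-carbonyl]-2-(4-hydroxyphenyl)-6,8-dimethoxy-5-oxo-3-phenyl-2,3,4,5-tetrahydro-1-benzoxepine-2-carboxylic acid
Conditions: Zn dust, AcOH/THF 1:4, 20 °C
Reagents that add atoms: none
Why: Zinc-induced reductive β-elimination of the trichloroethyl ester and of the trichloroethyl carbonate (the latter with loss of CO2) should free the hindered C2 acid and the phenol under acidic, non-hydrolytic conditions that leave the imide, the ketone and the three stereocentres untouched.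

Step 8
Reactants: 16 glycolaldehyde dimer (1,4-dioxane-2,5-diol); 17 ethyl 2-(triphenylphosphoranylidene)propanoate
Product: 18 ethyl (E)-4-hydroxy-2-methylbut-2-enoate
Conditions: CH2Cl2, 40 °C
Reagents that add atoms: none
Why: Wittig reaction of the stabilised, α-branched ylide with monomeric glycolaldehyde released from the dimer should give the (E)-trisubstituted enoate, as is usual for stabilised ylides.

Step 9
Reactants: 18 ethyl (E)-4-hydroxy-2-methylbut-2-enoate
Product: 19 (E)-4-hydroxy-2-methylbut-2-enoic acid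
Conditions: LiOH, THF/H2O, 0 → 20 °C; then aq. HCl to pH 2
Reagents that add atoms: lithium hydroxide, [Li+].[OH-]
Why: Saponification of the ethyl ester; the (E)-geometry prevents lactonisation to the butenolide.

Step 10
Reactants: 19 (E)-4-hydroxy-2-methylbut-2-enoic acid; 20 tert-butyl N-(4-aminobutyl)carbamate
Product: 21 tert-butyl N-[4-[[(E)-4-hydroxy-2-methylbut-2-enoyl]amino]butyl]carbamate
Conditions: DCC, HOBt, CH2Cl2/DMF, 0 → 20 °C
Reagents that add atoms: none
Why: Carbodiimide/HOBt amide coupling in which the primary amine should outcompete the primary alcohol for the active ester, so no hydroxyl protection is needed.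

Step 11
Reactants: 21 tert-butyl N-[4-[[(E)-4-hydroxy-2-methylbut-2-enoyl]amino]butyl]carbamate
Product: 22 (E)-N-(4-aminobutyl)-4-hydroxy-2-methylbut-2-enamide hydrochloride
Conditions: HCl (4 M in 1,4-dioxane), 0 °C
Reagents that add atoms: hydrogen chloride, Cl
Why: Acidolysis of the Boc carbamate through the tert-butyl cation gives the amine as its hydrochloride; the conjugated amide and the allylic alcohol should tolerate brief exposure to HCl at 0 °C.

Step 12
Reactants: 15 (2S,3S,4R)-4-[(S)-4-benzyl-2-oxo-1,3-oxazolidine-3-carbonyl]-2-(4-hydroxyphenyl)-6,8-dimethoxy-5-oxo-3-phenyl-2,3,4,5-tetrahydro-1-benzoxepine-2-carboxylic acid; 22 (E)-N-(4-aminobutyl)-4-hydroxy-2-methylbut-2-enamide hydrochloride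
Product: 23 (2S,3S,4R)-2-(4-hydroxyphenyl)-4-[[4-[[(E)-4-hydroxy-2-methylbut-2-enoyl]amino]butyl]carbamoyl]-6,8-dimethoxy-5-oxo-3-phenyl-2,3,4,5-tetrahydro-1-benzoxepine-2-carboxylic acid (CNP0300324.1)
Conditions: iPr2NEt (4 equiv), MeCN, 60 °C
Reagents that add atoms: none
Why: Acyl transfer from the β-keto acyl oxazolidinone to the primary amine (direct addition–elimination, or through the acylketene formed by E1cB loss of the oxazolidinone anion) should give the amide; the C2 carboxylate and the phenoxide are not acyl acceptors, the carboxylate blocks retro-Michael opening, and C4 re-equilibrates to the trans (4R) configuration.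

**Compound list**

1 | (4-hydroxyphenyl)acetic acid | OC(=O)Cc1ccc(O)cc1 | starting material
2 | (4-hydroxyphenyl)acetic acid 2,2,2-trichloroethyl ester | O=C(Cc1ccc(O)cc1)OCC(Cl)(Cl)Cl | intermediate
3 | [4-(2,2,2-trichloroethoxycarbonyloxy)phenyl]acetic acid 2,2,2-trichloroethyl ester | O=C(Cc1ccc(OC(=O)OCC(Cl)(Cl)Cl)cc1)OCC(Cl)(Cl)Cl | intermediate
4 | bromo[4-(2,2,2-trichloroethoxycarbonyloxy)phenyl]acetic acid 2,2,2-trichloroethyl ester (racemic) | O=C(OCC(Cl)(Cl)Cl)C(Br)c1ccc(OC(=O)OCC(Cl)(Cl)Cl)cc1 | intermediate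
5 | 3,5-dimethoxyphenol | COc1cc(O)cc(OC)c1 | starting material
6 | (3,5-dimethoxyphenoxy)[4-(2,2,2-trichloroethoxycarbonyloxy)phenyl]acetic acid 2,2,2-trichloroethyl ester (racemic) | COc1cc(OC)cc(OC(C(=O)OCC(Cl)(Cl)Cl)c2ccc(OC(=O)OCC(Cl)(Cl)Cl)cc2)c1 | intermediate
7 | (E)-2-cyano-3-phenylprop-2-enoic acid | OC(=O)/C(C#N)=C/c1ccccc1 | starting material
8 | (S)-4-benzyl-1,3-oxazolidin-2-one | O=C1N[C@@H](Cc2ccccc2)CO1 | starting material
9 | (E)-2-cyano-3-phenylprop-2-enoyl chloride (not isolated) | ClC(=O)/C(C#N)=C/c1ccccc1 | intermediate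
10 | (S)-4-benzyl-3-[(E)-2-cyano-3-phenylprop-2-enoyl]-1,3-oxazolidin-2-one | N#C/C(=C\c1ccccc1)C(=O)N1[C@@H](Cc2ccccc2)COC1=O | intermediate
11 | lithium enolate of 6, aryloxy oxygen cis to O–Li (not isolated) | [Li+].[O-]/C(OCC(Cl)(Cl)Cl)=C(\Oc1cc(OC)cc(OC)c1)c1ccc(OC(=O)OCC(Cl)(Cl)Cl)cc1 | intermediate
12 | (2S,3S)-5-[(S)-4-benzyl-2-oxo-1,3-oxazolidin-3-yl]-4-cyano-2-(3,5-dimethoxyphenoxy)-5-oxo-3-phenyl-2-[4-(2,2,2-trichloroethoxycarbonyloxy)phenyl]pentanoic acid 2,2,2-trichloroethyl ester, both C4 epimers (not isolated) | COc1cc(OC)cc(c1)O[C@](C(=O)OCC(Cl)(Cl)Cl)(c1ccc(OC(=O)OCC(Cl)(Cl)Cl)cc1)[C@H](c1ccccc1)C(C#N)C(=O)N1[C@@H](Cc2ccccc2)COC1=O | intermediate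
13 | (2S,3S)-4-[(S)-4-benzyl-2-oxo-1,3-oxazolidine-3-carbonyl]-6,8-dimethoxy-3-phenyl-2-(2,2,2-trichloroethoxycarbonyl)-2-[4-(2,2,2-trichloroethoxycarbonyloxy)phenyl]-3,4-dihydro-2H-1-benzoxepin-5-iminium trifluoromethanesulfonate, C4 labile (not isolated) | COc1cc(OC)c2c(c1)O[C@](C(=O)OCC(Cl)(Cl)Cl)(c1ccc(OC(=O)OCC(Cl)(Cl)Cl)cc1)[C@H](c1ccccc1)C(C(=O)N1[C@@H](Cc3ccccc3)COC1=O)C2=[NH2+].[O-]S(=O)(=O)C(F)(F)F | intermediate
14 | (2S,3S,4R)-4-[(S)-4-benzyl-2-oxo-1,3-oxazolidine-3-carbonyl]-6,8-dimethoxy-5-oxo-3-phenyl-2-[4-(2,2,2-trichloroethoxycarbonyloxy)phenyl]-2,3,4,5-tetrahydro-1-benzoxepine-2-carboxylic acid 2,2,2-trichloroethyl ester | COc1cc(OC)c2c(c1)O[C@](C(=O)OCC(Cl)(Cl)Cl)(c1ccc(OC(=O)OCC(Cl)(Cl)Cl)cc1)[C@H](c1ccccc1)[C@@H](C(=O)N1[C@@H](Cc3ccccc3)COC1=O)C2=O | intermediate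
15 | (2S,3S,4R)-4-[(S)-4-benzyl-2-oxo-1,3-oxazolidine-3-carbonyl]-2-(4-hydroxyphenyl)-6,8-dimethoxy-5-oxo-3-phenyl-2,3,4,5-tetrahydro-1-benzoxepine-2-carboxylic acid | COc1cc(OC)c2c(c1)O[C@](C(=O)O)(c1ccc(O)cc1)[C@H](c1ccccc1)[C@@H](C(=O)N1[C@@H](Cc3ccccc3)COC1=O)C2=O | intermediate
16 | glycolaldehyde dimer (1,4-dioxane-2,5-diol) | OC1COC(O)CO1 | starting material
17 | ethyl 2-(triphenylphosphoranylidene)propanoate | CCOC(=O)C(C)=P(c1ccccc1)(c1ccccc1)c1ccccc1 | starting material
18 | ethyl (E)-4-hydroxy-2-methylbut-2-enoate | CCOC(=O)/C(C)=C/CO | intermediate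
19 | (E)-4-hydroxy-2-methylbut-2-enoic acid | OC(=O)/C(C)=C/CO | intermediate
20 | tert-butyl N-(4-aminobutyl)carbamate | CC(C)(C)OC(=O)NCCCCN | starting material
21 | tert-butyl N-[4-[[(E)-4-hydroxy-2-methylbut-2-enoyl]amino]butyl]carbamate | CC(C)(C)OC(=O)NCCCCNC(=O)/C(C)=C/CO | intermediate
22 | (E)-N-(4-aminobutyl)-4-hydroxy-2-methylbut-2-enamide hydrochloride | [NH3+]CCCCNC(=O)/C(C)=C/CO.[Cl-] | intermediate
23 | (2S,3S,4R)-2-(4-hydroxyphenyl)-4-[[4-[[(E)-4-hydroxy-2-methylbut-2-enoyl]amino]butyl]carbamoyl]-6,8-dimethoxy-5-oxo-3-phenyl-2,3,4,5-tetrahydro-1-benzoxepine-2-carboxylic acid | COc1cc(OC)c2c(c1)O[C@](C(=O)O)(c1ccc(O)cc1)[C@H](c1ccccc1)[C@@H](C(=O)NCCCCNC(=O)/C(C)=C/CO)C2=O | target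

**Step count and risks**

Total step count: 12. Longest linear sequence: 7 steps (steps 1, 2, 3, 4, 6, 7, 12).

Steps most likely to fail:

1. Step 6 (Proposed new method). The conjugate addition may lose facial or simple diastereoselectivity if it runs through an open instead of the closed, lithium-bridged transition state. In the acid stage, acylation through the imide carbonyl or acidolysis of the C2–O1 bond may compete with ring closure. The fallback sets out from 6 and 10 and comes back at 14, with the two bond formations separated. The lithium enolate addition is run alone (LiN(SiMe3)2, toluene, −78 °C, aqueous NH4Cl work-up), and the open-chain adduct 12 is isolated and freed from minor diastereomers by crystallisation or chromatography. 12 is then cyclised under classical Houben–Hoesch conditions (dry HCl, ZnCl2, Et2O, 0 °C), which should precipitate the ketiminium chloride F1, and this salt is hydrolysed with warm water to 14.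

2. Step 12. The amine may attack the ring carbonyl of the oxazolidinone (opening of the auxiliary), or the acyl transfer may stall once the β-keto imide is deprotonated. The fallback sets out from 15 and comes back at 23. 15 is first treated with LiSEt (from EtSH and n-BuLi, THF, 0 °C), which cleaves hindered acyl oxazolidinones at the exocyclic carbonyl, to give the S-ethyl thioester F2. Silver-promoted aminolysis of this β-keto thioester with 22 (AgOCOCF3, Et3N, THF, 20 °C) should then give 23.

3. Step 4. The ambident 3,5-dimethoxyphenoxide may alkylate on carbon, or the carbonate group of 4 may transfer to the phenoxide. The fallback sets out from 3 and comes back at 6. Diazo transfer to 3 (4-acetamidobenzenesulfonyl azide, DBU, MeCN, 0 °C) gives the aryldiazoacetate F3. Rh2(OAc)4-catalysed O–H insertion of its carbenoid into neutral 5 (CH2Cl2, 20 °C) should give 6 without any phenoxide being present.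

**Further compounds**

F1 | step 6 | (2S,3S)-4-[(S)-4-benzyl-2-oxo-1,3-oxazolidine-3-carbonyl]-6,8-dimethoxy-3-phenyl-2-(2,2,2-trichloroethoxycarbonyl)-2-[4-(2,2,2-trichloroethoxycarbonyloxy)phenyl]-3,4-dihydro-2H-1-benzoxepin-5-iminium chloride | COc1cc(OC)c2c(c1)O[C@](C(=O)OCC(Cl)(Cl)Cl)(c1ccc(OC(=O)OCC(Cl)(Cl)Cl)cc1)[C@H](c1ccccc1)C(C(=O)N1[C@@H](Cc3ccccc3)COC1=O)C2=[NH2+].[Cl-]
F2 | step 12 | (2S,3S,4R)-4-(ethylsulfanylcarbonyl)-2-(4-hydroxyphenyl)-6,8-dimethoxy-5-oxo-3-phenyl-2,3,4,5-tetrahydro-1-benzoxepine-2-carboxylic acid | COc1cc(OC)c2c(c1)O[C@](C(=O)O)(c1ccc(O)cc1)[C@H](c1ccccc1)[C@@H](C(=O)SCC)C2=O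
F3 | step 4 | diazo[4-(2,2,2-trichloroethoxycarbonyloxy)phenyl]acetic acid 2,2,2-trichloroethyl ester | [N-]=[N+]=C(C(=O)OCC(Cl)(Cl)Cl)c1ccc(OC(=O)OCC(Cl)(Cl)Cl)cc1
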